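**Plan**

- Retrosynthesis: the pyranone is opened at O1–C2 (a phenol adding to an ynone). Both bonds at the C4 carbonyl, C4a–C4 and C4–C3, are then cut, leaving an aryl iodide, carbon monoxide and a C31 terminal alkyne.
- Enabling feature: C4 is a single carbonyl carbon flanked by C4a of the phloroglucinol-type ring A and by the C3=C2 unit of ring C that carries the nonacosyl chain, so it can enter as CO.
- Forward order: phloroglucinol is MOM-protected and iodinated; triacontanol is oxidised and homologated to the alkyne; the three components are joined to an open-chain aryl ynone; acid then frees the phenols and closes ring C, the only ring formed, last.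
- Stereochemistry: the target has no stereocentre and no stereogenic double bond, so nothing has to be set.

Key step: step 5

Remark: the target is achiral, so "single enantiomer" is read as the one constitution drawn. Chromone numbering (O1, C2, C3, C4, C4a, C5–C8, C8a) is used throughout.

**Route**

Step 1
Reactants: 1 phloroglucinol (anhydrous)
Product: 2 1,3,5-tris(methoxymethoxy)benzene
Conditions: NaH (3.5 equiv), MOMCl (3.5 equiv), DMF, 0 °C → rt
Reagents that add atoms: chloromethyl methyl ether (MOMCl), COCCl
Why: Triple O-alkylation of the phenoxide with chloromethyl methyl ether (Williamson-type MOM protection) should be favoured over C-alkylation because the oxocarbenium-like electrophile is hard and DMF leaves the oxygen anions free.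

Step 2
Reactants: 2 1,3,5-tris(methoxymethoxy)benzene
Product: 4 2-iodo-1,3,5-tris(methoxymethoxy)benzene, via 2-lithio-1,3,5-tris(methoxymethoxy)benzene 3 (not isolated)
Conditions: n-BuLi (1.1 equiv), THF, 0 °C, 1 h; then I2 (1.2 equiv), THF, −78 °C → rt
Reagents that add atoms: iodine, II
Why: Directed ortho-metalation: each ring C–H lies between two coordinating MOM ethers and all three are equivalent, so one equivalent of n-BuLi should give a single aryllithium whose iodine quench delivers the mono-iodide, the base-stable acetals being untouched.

Step 3
Reactants: 5 triacontan-1-ol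
Product: 6 triacontanal
Conditions: TEMPO (10 mol %), PhI(OAc)2 (1.2 equiv), CH2Cl2, 40 °C
Reagents that add atoms: none
Why: TEMPO/PhI(OAc)2 oxidation (oxoammonium-mediated alcohol oxidation) of a primary alcohol stops at the aldehyde in the absence of water, and refluxing dichloromethane should keep the waxy C30 substrate sufficiently dissolved.

Step 4
Reactants: 6 triacontanal; 7 dimethyl (1-diazo-2-oxopropyl)phosphonate
Product: 8 hentriacont-1-yne
Conditions: K2CO3 (2 equiv), MeOH/THF (1:1), rt → 35 °C
Reagents that add atoms: none
Why: Ohira–Bestmann modification of the Seyferth–Gilbert homologation: methanolysis of 7 liberates the diazomethylphosphonate anion, which converts the unbranched aldehyde into the terminal alkyne by Horner–Wadsworth–Emmons-type addition/elimination, loss of N2 and 1,2-hydrogen shift, under carbonate conditions mild enough to limit aldol side reactions.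

Step 5
Reactants: 4 2-iodo-1,3,5-tris(methoxymethoxy)benzene; 8 hentriacont-1-yne; 9 carbon monoxide
Product: 10 1-[2,4,6-tris(methoxymethoxy)phenyl]dotriacont-2-yn-1-one
Conditions: PdCl2(PPh3)2 (5 mol %), CuI (2 mol %), Et3N (3 equiv), THF, CO (5 bar), 45 °C, degassed
Reagents that add atoms: none
Why: Pd(0) inserts into the C–I bond of 4, the resulting arylpalladium iodide takes up CO and rearranges by aryl migration to an aroylpalladium complex, the copper acetylide generated from 8, CuI and Et3N transmetalates to it, and reductive elimination releases 10 with the C4a–C4 and C4–C3 bonds both newly formed. This is a carbonylative Sonogashira coupling, a known reaction of aryl iodides with terminal alkynes under CO. No ring is closed and no stereocentre is created here; the pyranone is left for step 6. The selectivity required is chemoselectivity for the acyl pathway over direct aryl–alkynyl coupling and over oxidative dimerisation of 8. The two ortho OMOM groups crowd the aryl–Pd bond and the three oxygens make the aryl group a good migrating group, so CO insertion should outpace transmetalation at the aryl stage, while CO pressure, a low copper loading and strict exclusion of oxygen support this. Since 4 has a mirror plane through the C–I axis, the two ortho oxygens of 10 are equivalent and no regiochemical question is passed on.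

Step 6
Reactants: 10 1-[2,4,6-tris(methoxymethoxy)phenyl]dotriacont-2-yn-1-one
Product: 12 5,7-dihydroxy-2-nonacosyl-4H-chromen-4-one, via 1-(2,4,6-trihydroxyphenyl)dotriacont-2-yn-1-one 11 (not isolated)
Conditions: conc. HCl, MeOH/THF (1:1), 60 °C
Reagents that add atoms: none
Why: Acid-catalysed acetal methanolysis frees the three phenols, and an ortho hydroxyl then adds to the β-carbon of the protonated ynone in a 6-endo-dig oxa-Michael cyclisation (the known acid-promoted closure of o-hydroxyaryl ynones to chromones) that forms O1–C2, the two ortho hydroxyls being equivalent and conjugate activation disfavouring the 5-exo mode.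

**Compound list**

1 | phloroglucinol (benzene-1,3,5-triol) | Oc1cc(O)cc(O)c1 | starting material
2 | 1,3,5-tris(methoxymethoxy)benzene | COCOc1cc(OCOC)cc(OCOC)c1 | intermediate
3 | 2-lithio-1,3,5-tris(methoxymethoxy)benzene | [Li]c1c(OCOC)cc(OCOC)cc1OCOC | intermediate
4 | 2-iodo-1,3,5-tris(methoxymethoxy)benzene | COCOc1cc(OCOC)c(I)c(OCOC)c1 | intermediate
5 | triacontan-1-ol | CCCCCCCCCCCCCCCCCCCCCCCCCCCCCCO | starting material
6 | triacontanal | CCCCCCCCCCCCCCCCCCCCCCCCCCCCCC=O | intermediate
7 | dimethyl (1-diazo-2-oxopropyl)phosphonate | COP(=O)(OC)C(=[N+]=[N-])C(C)=O | starting material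
8 | hentriacont-1-yne | CCCCCCCCCCCCCCCCCCCCCCCCCCCCCC#C | intermediate
9 | carbon monoxide | [C-]#[O+] | starting material
10 | 1-[2,4,6-tris(methoxymethoxy)phenyl]dotriacont-2-yn-1-one | CCCCCCCCCCCCCCCCCCCCCCCCCCCCCC#CC(=O)c1c(OCOC)cc(OCOC)cc1OCOC | intermediate
11 | 1-(2,4,6-trihydroxyphenyl)dotriacont-2-yn-1-one | CCCCCCCCCCCCCCCCCCCCCCCCCCCCCC#CC(=O)c1c(O)cc(O)cc1O | intermediate
12 | 5,7-dihydroxy-2-nonacosyl-4H-chromen-4-one (achiral) | CCCCCCCCCCCCCCCCCCCCCCCCCCCCCc1cc(=O)c2c(O)cc(O)cc2o1 | target

**Step count**

Total steps: 6. Longest linear sequence: 4 steps (1, 2, 5, 6 or 3, 4, 5, 6).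

**Steps most likely to fail**

Step 5. CO insertion may fail to keep pace, so that the aryl and alkynyl groups couple directly. Oxidative addition at the hindered, electron-rich C–I bond may be slow, leaving the alkyne to dimerise oxidatively. Free phosphine may isomerise the ynone. The fallback installs the carbonyl carbon at the aldehyde oxidation level and forms the same two bonds stepwise. It sets out from 2 and 8 and returns at 10. Compound 2 is lithiated as in step 2 to 3 and quenched with DMF (THF, 0 °C → rt) to give 2,4,6-tris(methoxymethoxy)benzaldehyde F1. Alkyne 8 is deprotonated with n-BuLi in THF at −20 °C to 1-lithiohentriacont-1-yne F2, which adds to F1 to give, after aqueous work-up, racemic 1-[2,4,6-tris(methoxymethoxy)phenyl]dotriacont-2-yn-1-ol F3. Activated MnO2 in CH2Cl2 at rt should oxidise this benzylic and propargylic alcohol to 10 without touching the acetals.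

Step 6. The ring may close in the 5-exo mode. The ynone may be intercepted by methanol or chloride to give adducts that cyclise only slowly. Prolonged acid may cleave the acyl group from the electron-rich ring. The fallback fixes the β-carbon as the only electrophilic site before the phenols are freed. It sets out from 10 and returns at 12. Aza-Michael addition of diethylamine (Et2NH, EtOH/THF, rt) should give (E)-3-(diethylamino)-1-[2,4,6-tris(methoxymethoxy)phenyl]dotriacont-2-en-1-one F4. Methanolic HCl in THF at 50 °C then removes the MOM groups, and the ortho phenol displaces diethylamine by addition–elimination at C2, which can only give the six-membered pyranone of 12.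

Step 4. The waxy aldehyde may precipitate from the methanolic medium, so that conversion stays incomplete and the carbonate base promotes self-aldol condensation. The fallback is a Corey–Fuchs sequence run entirely in good solvents for long-chain substrates. It sets out from 6 and returns at 8. CBr4 and PPh3 in CH2Cl2 (0 °C → rt) should convert 6 into 1,1-dibromohentriacont-1-ene F5. n-BuLi (2.2 equiv) in THF (−78 °C → rt) then effects bromine–lithium exchange and Fritsch–Buttenberg–Wiechell rearrangement, and aqueous quench gives 8.

**Further compounds**

F1 | step 5 | 2,4,6-tris(methoxymethoxy)benzaldehyde | O=Cc1c(OCOC)cc(OCOC)cc1OCOC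
F2 | step 5 | 1-lithiohentriacont-1-yne | CCCCCCCCCCCCCCCCCCCCCCCCCCCCCC#C[Li]
F3 | step 5 | racemic 1-[2,4,6-tris(methoxymethoxy)phenyl]dotriacont-2-yn-1-ol | CCCCCCCCCCCCCCCCCCCCCCCCCCCCCC#CC(O)c1c(OCOC)cc(OCOC)cc1OCOC
F4 | step 6 | (E)-3-(diethylamino)-1-[2,4,6-tris(methoxymethoxy)phenyl]dotriacont-2-en-1-one | CCN(CC)/C(CCCCCCCCCCCCCCCCCCCCCCCCCCCCC)=C/C(=O)c1c(OCOC)cc(OCOC)cc1OCOC
F5 | step 4 | 1,1-dibromohentriacont-1-ene | CCCCCCCCCCCCCCCCCCCCCCCCCCCCCC=C(Br)Br
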